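The carbocycle is cut at C4–C5 and C1–C6 (ionone numbering: C1 gem-dimethyl carbon, C3 ester carbinol, C5/C6 epoxide carbons). The feature exploited is that in the six-membered ring the C3 oxygen sits 1,4 to the chain-bearing C6, with a methyl on C5: exactly the pattern of a [4+2] adduct of a 2-silyloxydiene and a methyl-substituted ynal. One cycloaddition gives the ring, all three methyls, the C5=C6 alkene, a masked C3 ketone and the C7 formyl group. Its precursors are the kinetic triethylsilyl dienol ether of mesityl oxide and but-2-ynal. The three stereocentres follow from resolution at C3, hydroxyl-directed epoxidation and Mitsunobu inversion.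

Key step: step 3

Remark: the target is (3S,5R,6S) in ionone numbering (side chain C7=C8, C9 carbonyl), with the C3 ester on the ring face opposite the epoxide oxygen.
Remark: a triethylsilyl dienol ether replaces the trimethylsilyl one because it should survive heating, base-washed silica and the olefination, yet still cleave under mild acid methanolysis.
Remark: C3 is made racemic and then resolved, because the ring ketone is flanked by two CH2 groups (no reliable reagent-controlled facial bias) and the side-chain enone would compete for a chiral reducing catalyst.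

Step 1
Reactants: 1 mesityl oxide
Product: 2 4-methyl-2-(triethylsilyloxy)penta-1,3-diene
Conditions: LiN(iPr)2 (LDA), THF, −78 °C; then Et3SiCl, −78 °C → 0 °C; non-aqueous work-up (pentane, filtration), distillation
Reagents that add atoms: chlorotriethylsilane, CC[Si](Cl)(CC)CC
Why: Kinetic deprotonation of the enone at the α′-methyl group by the hindered amide base gives the cross-conjugated lithium dienolate, and its O-silylation (silyl enol ether formation) should give the 2-silyloxydiene; no stereocentre is formed.

Step 2
Reactants: 3 but-2-yn-1-ol
Product: 4 but-2-ynal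
Conditions: MnO2 (activated, excess), CH2Cl2, rt; filtration; toluene added and CH2Cl2 distilled off through a column
Reagents that add atoms: none
Why: Heterogeneous MnO2 oxidation of a propargylic alcohol stops at the aldehyde, and the volatile, polymerisation-prone ynal is carried on as a fresh toluene solution; no stereocentre is formed.

Step 3
Reactants: 2 4-methyl-2-(triethylsilyloxy)penta-1,3-diene; 4 but-2-ynal
Product: 5 2,6,6-trimethyl-4-(triethylsilyloxy)cyclohexa-1,4-diene-1-carbaldehyde
Conditions: toluene (concentrated), BHT (cat.), 100 °C, sealed vessel, 1.5 equiv of 2, no Lewis acid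
Reagents that add atoms: none
Why: This is a normal-electron-demand Diels–Alder reaction in which the electron-rich silyloxydiene adds across the C≡C bond of the ynal in a concerted but strongly asynchronous [4+2] process, the bond from the diene CH2 terminus (future C4) to the alkyne β-carbon (C5) running ahead of the bond from the CMe2 terminus (C1) to the α-carbon (C6). The closest known reaction type is the thermal cycloaddition of 2-silyloxybutadienes, mesityl-oxide-derived ones included, with acetylenic aldehydes, ketones and esters. The six-membered ring is closed by suprafacial π4s+π2s cycloaddition and emerges as a 1,4-cyclohexadiene that cannot aromatise because C1 is quaternary. No stereocentre is formed. The step needs para regiochemistry (silyloxy carbon opposite the formyl-bearing carbon) and addition to C≡C, not C=O: the first is secured because the silyloxy group makes the CH2 terminus the most nucleophilic diene carbon while the formyl group makes the β-alkyne carbon the most electrophilic, and the second by leaving out any Lewis acid, which would divert the silyl enol ether to Mukaiyama aldol addition at the aldehyde. The rod-shaped alkyne keeps the clash with the inward methyl group of the diene small, and BHT with excess diene should hold back ynal oligomerisation.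

Step 4
Reactants: 5 2,6,6-trimethyl-4-(triethylsilyloxy)cyclohexa-1,4-diene-1-carbaldehyde; 6 1-(triphenylphosphoranylidene)propan-2-one
Product: 7 (E)-4-[2,6,6-trimethyl-4-(triethylsilyloxy)cyclohexa-1,4-dien-1-yl]but-3-en-2-one
Conditions: toluene, 110 °C, prolonged heating; chromatography on Et3N-washed silica
Reagents that add atoms: none
Why: Wittig olefination with a ketone-stabilised ylide runs under neutral conditions that leave the silyl enol ether intact and should give the (E)-enone, with the hindrance of the doubly flanked formyl group answered by prolonged heating; no stereocentre is formed.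

Step 5
Reactants: 7 (E)-4-[2,6,6-trimethyl-4-(triethylsilyloxy)cyclohexa-1,4-dien-1-yl]but-3-en-2-one
Product: 9 rac-3-hydroxy-β-ionone (racemic (E)-4-(4-hydroxy-2,6,6-trimethylcyclohex-1-en-1-yl)but-3-en-2-one), via 3-oxo-β-ionone 8 (not isolated)
Conditions: PPTS (cat.), MeOH/CH2Cl2 (1:1), 0 °C; then NaBH4, −78 °C → −50 °C; aqueous NH4Cl
Reagents that add atoms: none
Why: Mild acid methanolysis protonates the enol ether at C2 and releases the C3 ketone without moving the C5=C6 bond, and chemoselective borohydride reduction in the same flask at low temperature should take the non-conjugated ring ketone much faster than the conjugated C9 dienone, so the isomerisation-prone β,γ-unsaturated ketone is never isolated; C3 is formed as the racemate on purpose.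

Step 6
Reactants: 9 rac-3-hydroxy-β-ionone
Product: 10 (3S)-3-hydroxy-β-ionone ((E)-4-[(4S)-4-hydroxy-2,6,6-trimethylcyclohex-1-en-1-yl]but-3-en-2-one)
Conditions: Burkholderia cepacia lipase (immobilised), vinyl acetate, MTBE, 30 °C, run slightly past half conversion; chromatographic separation from the acetate
Reagents that add atoms: none
Why: In this lipase-catalysed kinetic resolution by irreversible transesterification, the empirical size rule for secondary alcohols (large flank CH2–CMe2, medium flank CH2–C(Me)=) predicts acetylation of the (3R)-alcohol, so running past half conversion should leave the (3S)-alcohol in high enantiomeric purity; the C3 configuration is selected here, at the cost of at most half of the material.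

Step 7
Reactants: 10 (3S)-3-hydroxy-β-ionone
Product: 11 (3R,5R,6S)-5,6-epoxy-3-hydroxy-5,6-dihydro-β-ionone ((E)-4-[(1S,4R,6R)-4-hydroxy-2,2,6-trimethyl-7-oxabicyclo[4.1.0]heptan-1-yl]but-3-en-2-one; hydroxyl and epoxide oxygen on the same ring face)
Conditions: VO(acac)2 (cat.), t-BuOOH, toluene, 0 °C → rt
Reagents that add atoms: tert-butyl hydroperoxide, CC(C)(C)OO
Why: In this hydroxyl-directed epoxidation of a cyclic homoallylic alcohol, the C3 alkoxide bound to the vanadium peroxide delivers oxygen to the C5=C6 bond from its own ring face, setting C5 (R) and C6 (S) syn to the hydroxyl, while the electron-poor C7=C8 enone bond should not react with this electrophilic oxidant.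

Step 8
Reactants: 11 (3R,5R,6S)-5,6-epoxy-3-hydroxy-5,6-dihydro-β-ionone; 12 myristic acid
Product: 13 (3S,5R,6S)-5,6-epoxy-3-(tetradecanoyloxy)-5,6-dihydro-β-ionone ((1R,3S,6S)-1,5,5-trimethyl-6-[(E)-3-oxobut-1-en-1-yl]-7-oxabicyclo[4.1.0]heptan-3-yl tetradecanoate)
Conditions: PPh3, DIAD, THF, 0 °C → rt
Reagents that add atoms: none
Why: In this Mitsunobu esterification the alkoxyphosphonium ion at C3 is displaced by myristate in an SN2 reaction with inversion, turning (3R) into (3S) and placing the ester on the face opposite the epoxide, which cannot participate because it lies syn to the leaving group; epoxide and enone should survive these neutral conditions.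

Compound list
1 | mesityl oxide (4-methylpent-3-en-2-one) | CC(C)=CC(C)=O | starting material
2 | 4-methyl-2-(triethylsilyloxy)penta-1,3-diene | C=C(O[Si](CC)(CC)CC)C=C(C)C | intermediate
3 | but-2-yn-1-ol | CC#CCO | starting material
4 | but-2-ynal | CC#CC=O | intermediate
5 | 2,6,6-trimethyl-4-(triethylsilyloxy)cyclohexa-1,4-diene-1-carbaldehyde | O=CC1=C(C)CC(O[Si](CC)(CC)CC)=CC1(C)C | intermediate
6 | 1-(triphenylphosphoranylidene)propan-2-one | CC(=O)C=P(c1ccccc1)(c1ccccc1)c1ccccc1 | starting material
7 | (E)-4-[2,6,6-trimethyl-4-(triethylsilyloxy)cyclohexa-1,4-dien-1-yl]but-3-en-2-one | CC(=O)/C=C/C1=C(C)CC(O[Si](CC)(CC)CC)=CC1(C)C | intermediate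
8 | 3-oxo-β-ionone, (E)-4-(2,6,6-trimethyl-4-oxocyclohex-1-en-1-yl)but-3-en-2-one (not isolated) | CC(=O)/C=C/C1=C(C)CC(=O)CC1(C)C | intermediate
9 | rac-3-hydroxy-β-ionone, racemic (E)-4-(4-hydroxy-2,6,6-trimethylcyclohex-1-en-1-yl)but-3-en-2-one | CC(=O)/C=C/C1=C(C)CC(O)CC1(C)C | intermediate
10 | (3S)-3-hydroxy-β-ionone, (E)-4-[(4S)-4-hydroxy-2,6,6-trimethylcyclohex-1-en-1-yl]but-3-en-2-one | CC(=O)/C=C/C1=C(C)C[C@H](O)CC1(C)C | intermediate
11 | (3R,5R,6S)-5,6-epoxy-3-hydroxy-5,6-dihydro-β-ionone (hydroxyl syn to epoxide) | O[C@@H]1CC(C)(C)[C@]2(/C=C/C(C)=O)O[C@]2(C)C1 | intermediate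
12 | myristic acid (tetradecanoic acid) | CCCCCCCCCCCCCC(=O)O | starting material
13 | (3S,5R,6S)-5,6-epoxy-3-(tetradecanoyloxy)-5,6-dihydro-β-ionone (ester anti to epoxide) | CCCCCCCCCCCCCC(=O)O[C@H]1CC(C)(C)[C@]2(/C=C/C(C)=O)O[C@]2(C)C1 | target

Total step count: 8. Longest linear sequence: 7 steps (steps 1, 3, 4, 5, 6, 7, 8 from mesityl oxide); step 2 is a one-step side branch.

Steps most likely to fail

Step 3. The cycloaddition at the dimethyl-substituted diene terminus may be slow enough that thermal oligomerisation of the ynal or loss of the silyl group wins. The fallback sets out from 2 and comes back at 5. It replaces the concerted thermal reaction of the aldehyde by a Lewis-acid-driven stepwise annulation with an ester dienophile, for which carbonyl addition cannot compete. Diene 2 and methyl but-2-ynoate with EtAlCl2 in CH2Cl2 at low temperature (Mukaiyama–Michael addition, then closure of the aluminium allenoate onto the silyloxyallyl cation) should give methyl 2,6,6-trimethyl-4-(triethylsilyloxy)cyclohexa-1,4-diene-1-carboxylate F1. Reduction with iBu2AlH (toluene, −78 °C) should give [2,6,6-trimethyl-4-(triethylsilyloxy)cyclohexa-1,4-dien-1-yl]methanol F2, and MnO2 oxidation of this allylic alcohol returns aldehyde 5.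

Step 4. Olefination at the formyl group, which is flanked by a quaternary carbon and a substituted alkene carbon, may be so slow that prolonged heating erodes the silyl enol ether before conversion is complete. The fallback sets out from 5 and comes back at 7, replacing the olefination by aldol addition and elimination. The lithium enolate of acetone (LiN(iPr)2, THF, −78 °C) should add to 5 to give rac-4-hydroxy-4-[2,6,6-trimethyl-4-(triethylsilyloxy)cyclohexa-1,4-dien-1-yl]butan-2-one F3. MsCl/Et3N should convert it into 4-(methylsulfonyloxy)-4-[2,6,6-trimethyl-4-(triethylsilyloxy)cyclohexa-1,4-dien-1-yl]butan-2-one F4, and DBU-induced E1cB loss of methanesulfonate gives the (E)-enone 7.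

Step 6. The lipase may discriminate the enantiomers weakly, or in the opposite sense, because both flanks of the carbinol are CH2 groups. The fallback sets out from 9 and comes back at 10, using classical resolution through diastereomers. Esterification of 9 with (S)-O-methylmandelic acid (EDC, cat. DMAP, CH2Cl2) should give (1S)-3,5,5-trimethyl-4-[(E)-3-oxobut-1-en-1-yl]cyclohex-3-en-1-yl (2S)-2-methoxy-2-phenylacetate F5 together with its diastereomer (1R)-3,5,5-trimethyl-4-[(E)-3-oxobut-1-en-1-yl]cyclohex-3-en-1-yl (2S)-2-methoxy-2-phenylacetate F6. The two would be separated by chromatography or crystallisation, and K2CO3/MeOH methanolysis of F5 releases 10.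

Further compounds
F1 | step 3 | methyl 2,6,6-trimethyl-4-(triethylsilyloxy)cyclohexa-1,4-diene-1-carboxylate | COC(=O)C1=C(C)CC(O[Si](CC)(CC)CC)=CC1(C)C
F2 | step 3 | [2,6,6-trimethyl-4-(triethylsilyloxy)cyclohexa-1,4-dien-1-yl]methanol | OCC1=C(C)CC(O[Si](CC)(CC)CC)=CC1(C)C
F3 | step 4 | rac-4-hydroxy-4-[2,6,6-trimethyl-4-(triethylsilyloxy)cyclohexa-1,4-dien-1-yl]butan-2-one | CC(=O)CC(O)C1=C(C)CC(O[Si](CC)(CC)CC)=CC1(C)C
F4 | step 4 | rac-4-(methylsulfonyloxy)-4-[2,6,6-trimethyl-4-(triethylsilyloxy)cyclohexa-1,4-dien-1-yl]butan-2-one | CC(=O)CC(OS(C)(=O)=O)C1=C(C)CC(O[Si](CC)(CC)CC)=CC1(C)C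
F5 | step 6 | (1S)-3,5,5-trimethyl-4-[(E)-3-oxobut-1-en-1-yl]cyclohex-3-en-1-yl (2S)-2-methoxy-2-phenylacetate | CO[C@H](C(=O)O[C@@H]1CC(C)(C)C(/C=C/C(C)=O)=C(C)C1)c1ccccc1
F6 | step 6 | (1R)-3,5,5-trimethyl-4-[(E)-3-oxobut-1-en-1-yl]cyclohex-3-en-1-yl (2S)-2-methoxy-2-phenylacetate | CO[C@H](C(=O)O[C@H]1CC(C)(C)C(/C=C/C(C)=O)=C(C)C1)c1ccccc1
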